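The constants were drawn at random within sensible limits; no experiment stands behind them.

The constants k3 and k4 set a floor: a living end adds free monomer at k3[living end][free monomer] and gives it back at k4[living end], so net growth stops at [free monomer] = k4/k3 = 3.21 mM, the equilibrium monomer concentration.

    free monomer → uncatalysed product (k1 = 0.00144 s⁻¹)
    free monomer + initiator → living end + monomer in chains (k2 = 10.0 M⁻¹ s⁻¹)
    free monomer + living end → monomer in chains + living end, rate k3*[living end]*[free monomer] (k3 = 112 M⁻¹ s⁻¹)
    monomer in chains + living end → free monomer + living end, rate k4*[living end] as long as [monomer in chains] is above zero (k4 = 0.359 s⁻¹)

- dusk: free monomer 0.039 M; initiator 0.78 mM; time 15 s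
- dawn: free monomer 0.039 M; initiator 0.25 mM; time 15 s

- which of the two ends with the longer chains by the average number of monomer units in a chain (chains begun, living or dead) ("neither" if they lie within 10%) (dusk / dawn / neither)
- average number of monomer units in a chain (chains begun, living or dead) at the end, dusk
- average number of monomer units in a chain (chains begun, living or dead) at the end, dawn

- the average divides the monomer in chains by the number of chains begun, living and dead together
- run time (dusk): 15 s

Work in logarithms. Call [free monomer] minus that floor the excess. It starts at 35.8 mM, and since net growth is k3[living end] times the excess, its logarithm falls in a straight line while [living end] holds still.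

My first estimate is that each initiator gives one living end at once, so [living end] equals the initiator charge. The excess then loses one decade, a factor of 10, in a time of 2.3 divided by k3[living end]. That gives 82.1 s in dawn and 26.3 s in dusk, and I carry this decade time, the time for the excess to lose one decade.

But living ends do not appear at once. At the charge, initiator has a lifetime 1/(k2[free monomer]) of 2.56 s, shorter than the run. Since 5.86 lifetimes fit into 15 s, I divide by the whole charge but start the clock 2.56 s late.

Free monomer also leaves by the uncatalysed step, but k1, 0.00144 s⁻¹, is less than k3 times the dawn charge, 0.0280 s⁻¹, so I drop that step.

Units per chain are then the excess, times one minus 10 to the power of minus the decades lost, over the charge: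

| Flask | Decade time | Decades lost | Units per chain |
|---|---|---|---|
| dusk | 26.3 s | 0.472 | 30.4 |
| dawn | 82.1 s | 0.151 | 42.1 |

So I commit to dawn: it loses fewer decades than dusk, yet shares its monomer among about a third as many chains.

The forecast says dawn, with 30.5 for dusk and 42.2 for dawn, on the ground that "Less initiator means fewer chains".

The flask gives 30.6 in dusk and 42.3 in dawn, so dawn ends with the longer chains. The step to uncatalysed product, which holds 1.87% of the charged free monomer in dawn at 15.0 s, makes no difference to the dawn average. Leave dawn until 40 s: the decade time 82.1 s gives 0.456 decades and so 93.0 units per chain, and that flask reads 90.6.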